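The trap in these flasks is to take X at its peak for X at the end: Tuesday's run read 80 % at 8.00 min and 64 % at 20.0 min, from one flask.

| flask | Q | G | remark | time |
|---|---|---|---|---|
| Friday's | 0.017 M (in portions, 4) | 0.0594 M | run made earlier; portions every 40 s |  |
| Sunday's | 0.055 M (in portions, 4) | 0.0594 M | run made earlier; portions every 40 s |  |
| Monday's | 0.24 M (in portions, 4) | 0.0594 M | run made earlier; portions every 40 s |  |
| Tuesday's | 0.054 M (in portions, 4) | 0.096 M | run made earlier; portions every 40 s |  |
| violet | 0.080 M (in portions, 4) | 0.250 M | the portions of Q follow each other after 150 s, the first at the start | 30 min |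
| green | 0.20 M (in portions, 4) | 0.0300 M | the portions of Q follow each other after 40 s, the first at the start | 30 min |
| ochre | 0.015 M (in portions, 4) | 0.0800 M | the portions of Q follow each other after 40 s, the first at the start | 30 min |
| blue | 0.054 M (in portions, 4) | 0.0594 M | the portions of Q follow each other after 40 s, the first at the start | 30 min |

- Friday's (time / min: X / %, Q / %): 2.00: 31, 41; 5.00: 75, 26; 10.0: 87, 6; 15.0: 85, 3; 20.0: 86, 0
- Sunday's (time / min: X / %, Q / %): 2.00: 26, 44; 5.00: 59, 37; 10.0: 66, 24; 15.0: 64, 13; 20.0: 59, 15
- Monday's (time / min: X / %, Q / %): 1.50: 11, 61; 3.00: 20, 80; 6.00: 21, 74; 12.0: 17, 76; 20.0: 15, 72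
- Tuesday's (time / min: X / %, Q / %): 4.00: 72, 25; 8.00: 80, 8; 12.0: 71, 8; 15.0: 72, 5; 20.0: 64, 0

(readings scatter by 2 percentage points)

- the analysis behind the earlier runs scatters by 2 percentage points, standard deviation

1. the flasks by amount of X, in percent of the Q charged, highest first, at 30 min (violet / green / ochre / blue)
2. the same order at 3.0 min (violet / green / ochre / blue)
3. the amount of X, in percent of the Q charged of the flask you put first, at 30 min
4. the amount of X, in percent of the Q charged of the flask you put last, at 30 min

One chemist counts equivalents: X cannot pass the smaller charge, so green, short of G, has a ceiling of 15.0 %, and the others rank by their excess of G, which puts ochre at 5.33 equivalents, violet at 3.12 and blue at 1.10, and so violet above blue.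

The other chemist, whose side I take, reads the fall after the peak. Monday's X stood at 21 % at 6.00 min, close under its ceiling of 24.8 %, and fell to 15 % at 20.0 min. Taken as second order in c(X), that fall gives a fade constant k of 0.567 /M/min, a reading that carries the scatter of 2 percentage points on each X.

The reciprocal of k times the time is then the crossing concentration c×, 0.0588 M at 30 min, the amount of X that is down to half by that time. A flask whose smaller charge lies below c× is held by its equivalents, and one above it by the fade. The share of X surviving is one over one plus the smaller charge divided by c×, and this share multiplies the ceiling.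

My reckoning gives ochre 79.7 %, blue 52.1 %, violet 42.4 % and green 9.93 %, so blue stands above violet, since the share falls as the smaller charge rises and c(Q) in blue is less than in violet. With c(Q) in blue at 0.918 times c×, and c× a reading that carries the scatter, I do not place blue on either side of the crossing.

The forecast takes the fade side, on the grounds that “X is then lost slowly, second order in X”. It gives ochre > blue > violet > green at 30 min, ochre > blue > violet > green at 3.0 min, 80 % for the first flask and 11 % for the last, the last a little above my figure for green.

The flasks give ochre > blue > violet > green at 30 min and ochre > blue > violet > green at 3.0 min, with ochre at 78.5 %, blue at 50.5 %, violet at 42.8 % and green at 9.17 %, so the forecast held and blue stands above violet. The equivalents keep their region in a flask short of G read early: at 3.0 min, when c× is 0.588 M, green reads 13.2 % under its ceiling.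

    G → L (k = 4.64 × 10⁻⁴ /s)
    X + E → D (k = 0.0118 /M/s)
    Q + G → X + E (k = 0.129 /M/s)

In ochre at 11.4 min, the half-life of Q by Q + G → X + E is 1.9 min, against 71 min for X by X + E → D. G → L, with a half-life of 25 min in ochre, makes no difference to the X that ochre ends with.

Ochre's recipe with c(Q) raised to 0.025 M lies below c× still, and the survival share gives 70.2 % at 30 min; that flask gives 68.9 %.

Readings and results were generated by integration with made-up constants.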